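Crystals count as product, so the product at the end is the charge less what is still starting material or dormant form.

| setting | beta | delta | Thursday's | Wednesday's |
|---|---|---|---|---|
| starting material | 0.34 M | 0.34 M | 0.34 M | 0.34 M |
| catalyst | 0.16 mM | 0.21 mM | 0.25 mM | 0.34 mM |
| remark | run made earlier | run made earlier |  |  |
| time |  |  | 40 h | 20 h |

| run | time / h | product / % | starting material / % |
|---|---|---|---|
| beta | 1.50 | 23 | 75 |
| beta | 3.00 | 44 | 51 |
| beta | 6.00 | 59 | 28 |
| beta | 10.0 | 76 | 11 |
| beta | 20.0 | 85 | 1 |
| delta | 1.50 | 29 | 68 |
| delta | 3.00 | 49 | 47 |
| delta | 6.00 | 67 | 17 |
| delta | 10.0 | 82 | 8 |
| delta | 20.0 | 86 | 3 |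

(readings scatter by 2 percentage points)

- what is said of product includes crystals
- crystals is a solid; its amount is given per volume of the solution
- the numbers in the tables scatter with a standard deviation of 2 percentage points
- steps under discussion: starting material + catalyst -> catalyst + product; crystals <-> product; starting material <-> dormant form

1. which of the two ends with the higher amount of product, in percent of the starting material charged ("neither" if they lie within 2 percentage points) (Thursday's / Wednesday's / neither)
2. product at the end, in percent of the starting material charged, Thursday's
3. product at the end, in percent of the starting material charged, Wednesday's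

1. At 10.0 h the beta run has product 76% and a gap in its balance of 13.0% of the charge. The delta run has 82% and 10.0%. I read the gap as dormant form.

2. The path to product scales with the catalyst and the path to dormant form does not, so gap over product should equal some fixed catalyst amount over the catalyst charged. Beta gives 0.0274 mM and delta 0.0256 mM. I use the mean, 0.0265 mM, the amount at which both paths run equally fast.

3. Catalyst charged over that amount gives 9.44 for Thursday's and 12.8 for Wednesday's. This number B, the parts going to product for each part going dormant, is a selectivity factor.

4. The parked share is one part in 1 + B: 9.58% for Thursday's and 7.23% for Wednesday's. On B alone, Wednesday's leads by 2.3 percentage points, more than the margin.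

5. But Thursday's stands twice as long, and the dormant form can return. The mean gap goes from 11.5% at 10.0 h to 12.5% at 20.0 h, so no fall shows. A fall of 2.8 points, one standard deviation of that difference, corresponds to a return at 0.0282 /h, and as a guess I take half of that, 0.0141 /h. I then reckon product at 94.6% for Thursday's and 94.5% for Wednesday's, a difference smaller than the margin. So one number was not enough, and I say neither.

6. The forecast also says neither, with 94% (90% to 98%) for Thursday's and 93% (90% to 96%) for Wednesday's, since “the faster catalyst and the longer time roughly offset each other”.

7. The flask gives 93.4% for Thursday's and 93.7% for Wednesday's: neither.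

    starting material + catalyst → catalyst + product (k = 0.308 /M/s)
    crystals ⇌ product, rate k2*(cs2 - [product]) while solid is left; crystals form when [product] > cs2 (solubility = 0.290 M, k = 2.73 × 10⁻⁴ /s)
    starting material ⇌ dormant form (K = 2.12, k = 8.76 × 10⁻⁶ /s)

In Thursday's flask at 2.38 h the catalyst path uses starting material 8.8 times as fast as the forward step into dormant form. With the return I took, B = 9.44 leaves 5.45% parked in Thursday's at 40.0 h, and that flask holds 6.24% as dormant form. The same flask as Thursday's with 0.150 mM of catalyst has B = 5.66, which parks 15.0% and after the same return leaves 8.53%. That flask holds 10.2% as dormant form at 40.0 h.

The earlier runs and the new flask were generated by integration for substances that don't exist; noise was put on by code.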